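A direct plan would build the dichlorinated diaryl ether A1 first, attach both three-carbon units by a twofold Suzuki coupling to the bis(allyl aryl ether) A2,
form both C4–C4a bonds by a twofold aromatic Claisen rearrangement to the bis(allylphenol) A3, set C3 and C3' by asymmetric hydroboration to the diol A4,
and close both pyran rings by Mitsunobu etherification.
Its weakest steps would be the Claisen rearrangement (two ortho carbons would compete at each end, near 190 °C),
the hydroboration (aryl would have to be told from arylmethyl on a 1,1-disubstituted alkene, twice),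
and the silyl capping and uncapping around them, which would add length without adding skeleton.

The route rests on cutting each C3–C1' bond back to a chalcone: the two B rings, already joined through O as a dialdehyde, are condensed with two ring A acetophenones, and a twofold biomimetic oxidative 1,2-aryl shift then moves each B ring from the former formyl carbon (which becomes C2) to its neighbour (C3), after which O1 closes ring C onto C2. One operation thus makes both hindered C3–aryl bonds and both pyranone rings, with the C4–C4a bonds bought in the acetophenone. C3 is left trigonal beside a carbonyl group, so one transfer-hydrogenation catalyst sets both centres with dynamic kinetic resolution; no sigmatropic regiochemistry, alkene hydroboration, silyl group or separate ring closure remains.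

Key step: step 6

Remark: both stereocentres are read from the SMILES as R (3R,3'R); the sense of induction in step 7 is assigned by analogy with aryl alkyl ketones, and the (S,S) catalyst would be used if the opposite sense were found.

Step 1
Reactants: 1 3-fluorocatechol
Product: 3 4-fluoro-2,3-dihydroxybenzaldehyde, via hydroxymethyl catechol 2 (not isolated)
Conditions: MgCl2 (3 equiv), Et3N (6 equiv), (CH2O)n (8 equiv), MeCN, reflux; aq HCl work-up
Reagents that add atoms: paraformaldehyde (as formaldehyde), C=O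
Why: Magnesium-mediated ortho-formylation of a phenol (Casnati–Skattebøl reaction), in which the magnesium phenoxide delivers formaldehyde only to a free ortho carbon, which 3-fluorocatechol has only at C6, and a second formaldehyde oxidises the benzylic alkoxide by hydride transfer.

Step 2
Reactants: 3 4-fluoro-2,3-dihydroxybenzaldehyde
Product: 5 3-(benzyloxy)-4-fluoro-2-methoxybenzaldehyde, via mono-benzyl ether 4 (not isolated)
Conditions: NaH (2.2 equiv), DMSO, rt; BnBr (1.0 equiv), rt; then MeI (2 equiv), rt → 40 °C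
Reagents that add atoms: benzyl bromide, BrCc1ccccc1; iodomethane, CI
Why: Sequential Williamson etherification of the dianion, in which the 2-oxide is chelated and conjugated to the formyl group and is the weaker nucleophile, so that one equivalent of benzyl bromide should go to O3 and the remaining 2-phenoxide is then methylated in the same flask.

Step 3
Reactants: 5 3-(benzyloxy)-4-fluoro-2-methoxybenzaldehyde
Product: 7 3-(benzyloxy)-4-hydroxy-2-methoxybenzaldehyde, via sulfonylethyl aryl ether 6 (not isolated)
Conditions: MeSO2CH2CH2OH (1.5 equiv), NaH (3 equiv), DMF, 0 °C → rt; aq HCl work-up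
Reagents that add atoms: 2-(methylsulfonyl)ethanol, CS(=O)(=O)CCO (its oxygen becomes the phenol oxygen of 7; the rest stays only in intermediate 6)
Why: Nucleophilic aromatic substitution of the fluoride para to the formyl group by the alkoxide, followed by E1cB loss of methyl vinyl sulfone from the aryl ether, a mild hydroxide-surrogate sequence that avoids Cannizzaro chemistry of the aldehyde.

Step 4
Reactants: 7 3-(benzyloxy)-4-hydroxy-2-methoxybenzaldehyde; 5 3-(benzyloxy)-4-fluoro-2-methoxybenzaldehyde (1.05 equiv)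
Product: 8 4,4'-oxybis[3-(benzyloxy)-2-methoxybenzaldehyde]
Conditions: K2CO3 (2 equiv), DMSO, 110 °C, N2
Reagents that add atoms: none
Why: Nucleophilic aromatic substitution (addition–elimination through a Meisenheimer complex stabilised by the para formyl group) should give the symmetrical diaryl ether, which already carries both future C2 carbons as its formyl groups.

Step 5
Reactants: 8 4,4'-oxybis[3-(benzyloxy)-2-methoxybenzaldehyde]; 9 1-[4-(benzyloxy)-2-hydroxyphenyl]ethan-1-one (2.2 equiv)
Product: 10 (2E,2'E)-3,3'-[oxybis(3-(benzyloxy)-2-methoxy-4,1-phenylene)]bis{1-[4-(benzyloxy)-2-hydroxyphenyl]prop-2-en-1-one}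
Conditions: KOH (50% aq), EtOH/THF, rt, 48 h; then aq HCl to pH 3
Reagents that add atoms: none
Why: Twofold Claisen–Schmidt (crossed aldol) condensation of a non-enolisable dialdehyde with the methyl ketone, in which E1cB dehydration gives the E enones and the strongly basic medium keeps the 2'-phenoxide chalcone from closing to the flavanone.

Step 6
Reactants: 10 bis(2'-hydroxychalcone)
Product: 12 3,3'-[oxybis(3-(benzyloxy)-2-methoxy-4,1-phenylene)]bis[7-(benzyloxy)-4H-chromen-4-one], via bis(dimethyl acetal) 11 (not isolated)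
Conditions: Tl(NO3)3·3H2O (2.4 equiv), MeOH/CH2Cl2 (3:1), rt; TlNO3 filtered off; then 10% aq HCl, MeOH/THF, 60 °C
Reagents that add atoms: methanol, CO (the methoxy groups of intermediate 11 only; none of its atoms stay in 12)
Why: Trivalent thallium and methanol should add across each enone C=C with methoxy at the benzylic carbon and thallium at the α-carbon, after which the C–Tl bond ionises with reduction to monovalent thallium while ring B shifts from the benzylic to the α-carbon through a bridged phenonium ion, and the oxocarbenium ion left at the old benzylic carbon is trapped by methanol as the dimethyl acetal 11. The closest known reaction type is the thallium trinitrate rearrangement of 2'-hydroxychalcones to isoflavones, the laboratory counterpart of the aryl shift by which plants turn flavanones into isoflavonoids. On warming with HCl each ring C closes by 6-exo-trig attack of the 2'-hydroxyl (future O1) on the oxocarbenium ion of the acetal carbon (future C2), and loss of methanol from the 2-methoxyisoflavanone gives the chromone. No stereocentre survives the step: the α-carbon of 11 is stereogenic but becomes the trigonal C3 of the chromone, beside the C4 carbonyl group, which is what lets one catalyst set both centres in the next step. The step needs aryl migration to win over acyl migration and over oxidative closure of the 2'-hydroxyl onto the alkene (aurone or flavone formation), and ring B should secure this because its migrating carbon C1' is para to the diaryl ether oxygen and ortho to a methoxy group, which stabilise the phenonium ion, while the acyl group migrates poorly. The benzyl ethers and the diaryl ether should be inert to the reagent, and the two ends react independently.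

Step 7
Reactants: 12 bis(isoflavone)
Product: 14 (3R,3'R,4R,4'R)-3,3'-[oxybis(3-(benzyloxy)-2-methoxy-4,1-phenylene)]bis[7-(benzyloxy)chroman-4-ol] (each ring 3,4-cis), via bis(isoflavanone) 13 (not isolated)
Conditions: RuCl[(R,R)-TsDPEN](p-cymene) (10 mol%), HCO2H/Et3N (5:2), EtOAc/DMF, 45 °C
Reagents that add atoms: none
Why: Noyori–Ikariya asymmetric transfer hydrogenation with dynamic kinetic resolution, in which the Ru–H species first reduces each chromone C2=C3 bond by conjugate hydride addition, the isoflavanone 13 epimerises at C3 through its enol in the basic medium, and the (R,R) catalyst reduces the C4 carbonyl to the 4R carbinol (the sense known for aryl alkyl ketones) fastest in the enantiomer whose C3 aryl group is anti to the incoming hydride, so that the cis (3R,4R) arrangement should result at both ends and, the two ends being set independently, the minor pathway should end mainly in a separable diastereomer.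

Step 8
Reactants: 14 bis(cis-isoflavan-4-ol)
Product: 15 (3R,3'R)-3,3'-[oxybis(3-hydroxy-2-methoxy-4,1-phenylene)]bis(chroman-7-ol) (CNP0116832.1)
Conditions: H2 (3 atm), 10% Pd/C, EtOH/EtOAc, AcOH (5 vol%), rt → 40 °C
Reagents that add atoms: none
Why: Catalytic hydrogenolysis should cleave the four O-benzyl bonds and the two benzylic C4–O bonds (activated by the para 7-oxygen and by O1), as is general for 7-oxygenated isoflavan-4-ols, while C3, the diaryl ether and the chroman C–O bonds are not touched, so that the 3R configuration is carried into the target.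

**Compound list**

1 | 3-fluorocatechol (3-fluorobenzene-1,2-diol) | Oc1cccc(F)c1O | starting material
2 | 3-fluoro-6-(hydroxymethyl)benzene-1,2-diol (magnesium salt in the flask) | OCc1ccc(F)c(O)c1O | intermediate
3 | 4-fluoro-2,3-dihydroxybenzaldehyde | O=Cc1ccc(F)c(O)c1O | intermediate
4 | 3-(benzyloxy)-4-fluoro-2-hydroxybenzaldehyde (sodium salt in the flask) | O=Cc1ccc(F)c(OCc2ccccc2)c1O | intermediate
5 | 3-(benzyloxy)-4-fluoro-2-methoxybenzaldehyde | COc1c(C=O)ccc(F)c1OCc1ccccc1 | intermediate
6 | 3-(benzyloxy)-2-methoxy-4-[2-(methylsulfonyl)ethoxy]benzaldehyde | COc1c(C=O)ccc(OCCS(C)(=O)=O)c1OCc1ccccc1 | intermediate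
7 | 3-(benzyloxy)-4-hydroxy-2-methoxybenzaldehyde | COc1c(C=O)ccc(O)c1OCc1ccccc1 | intermediate
8 | 4,4'-oxybis[3-(benzyloxy)-2-methoxybenzaldehyde] | COc1c(C=O)ccc(Oc2ccc(C=O)c(OC)c2OCc2ccccc2)c1OCc1ccccc1 | intermediate
9 | 1-[4-(benzyloxy)-2-hydroxyphenyl]ethan-1-one | CC(=O)c1ccc(OCc2ccccc2)cc1O | starting material
10 | (2E,2'E)-3,3'-[oxybis(3-(benzyloxy)-2-methoxy-4,1-phenylene)]bis{1-[4-(benzyloxy)-2-hydroxyphenyl]prop-2-en-1-one} | COc1c(/C=C/C(=O)c2ccc(OCc3ccccc3)cc2O)ccc(Oc2ccc(/C=C/C(=O)c3ccc(OCc4ccccc4)cc3O)c(OC)c2OCc2ccccc2)c1OCc1ccccc1 | intermediate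
11 | 2,2'-[oxybis(3-(benzyloxy)-2-methoxy-4,1-phenylene)]bis{1-[4-(benzyloxy)-2-hydroxyphenyl]-3,3-dimethoxypropan-1-one} (diastereomer mixture) | COc1c(C(C(OC)OC)C(=O)c2ccc(OCc3ccccc3)cc2O)ccc(Oc2ccc(C(C(OC)OC)C(=O)c3ccc(OCc4ccccc4)cc3O)c(OC)c2OCc2ccccc2)c1OCc1ccccc1 | intermediate
12 | 3,3'-[oxybis(3-(benzyloxy)-2-methoxy-4,1-phenylene)]bis[7-(benzyloxy)-4H-chromen-4-one] | COc1c(-c2coc3cc(OCc4ccccc4)ccc3c2=O)ccc(Oc2ccc(-c3coc4cc(OCc5ccccc5)ccc4c3=O)c(OC)c2OCc2ccccc2)c1OCc1ccccc1 | intermediate
13 | 3,3'-[oxybis(3-(benzyloxy)-2-methoxy-4,1-phenylene)]bis[7-(benzyloxy)chroman-4-one] (C3 epimerising) | COc1c(C2COc3cc(OCc4ccccc4)ccc3C2=O)ccc(Oc2ccc(C3COc4cc(OCc5ccccc5)ccc4C3=O)c(OC)c2OCc2ccccc2)c1OCc1ccccc1 | intermediate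
14 | (3R,3'R,4R,4'R)-3,3'-[oxybis(3-(benzyloxy)-2-methoxy-4,1-phenylene)]bis[7-(benzyloxy)chroman-4-ol] | COc1c([C@@H]2COc3cc(OCc4ccccc4)ccc3[C@@H]2O)ccc(Oc2ccc([C@@H]3COc4cc(OCc5ccccc5)ccc4[C@@H]3O)c(OC)c2OCc2ccccc2)c1OCc1ccccc1 | intermediate
15 | (3R,3'R)-3,3'-[oxybis(3-hydroxy-2-methoxy-4,1-phenylene)]bis(chroman-7-ol) | COc1c([C@@H]2COc3cc(O)ccc3C2)ccc(Oc2ccc([C@@H]3COc4cc(O)ccc4C3)c(OC)c2O)c1O | target

**Step count and risks**

Total: 8 steps. Longest linear sequence: 8 steps (1 to 15); acetophenone 9 enters at step 5.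

Steps most likely to fail:

Step 6 (key step). The oxidant may divert to closure of the 2'-hydroxyl onto the alkene, or the twofold rearrangement may stall after one end and leave mixed material. The fallback is a non-oxidative acyl shift and sets out from 10. The two 2'-hydroxyls would be capped (MOMCl, NaH, DMF) to give the bis(methoxymethyl ether) F1. The enones would be epoxidised (H2O2, NaOH, MeOH/THF; Weitz–Scheffer epoxidation) to the bis(epoxide) F2. BF3·OEt2 (CH2Cl2, 0 °C) should then open each epoxide at the benzylic carbon and shift the acyl group to it, giving the bis(α-formyl ketone) F3, which has the same skeleton as 11 at the aldehyde oxidation level. HCl in MeOH would remove the methoxymethyl groups and cyclodehydrate, and the route is rejoined at 12.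

Step 7. Conjugate reduction of the vinylogous ester may be incomplete, or the rate difference in the dynamic kinetic resolution may be too small at one end, which would give mixed diastereomers. The fallback sets out from 12. NaBH4 (THF/EtOH) would give the bis(isoflavan-4-ol) F4 as a stereoisomer mixture, and acid dehydration (TsOH, toluene, 80 °C) the bis(isoflav-3-ene) F5. Asymmetric hydrogenation of the two trisubstituted cyclic alkenes with [Ir(cod)(tBu-PHOX)]BArF (the enantiomer that gives the R centre; H2, 50 bar, CH2Cl2) should give the tetrabenzyl bis(isoflavan) F6. Neutral hydrogenolysis (H2, Pd/C, EtOAc/MeOH) then comes back to the route at 15.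

Step 8. The benzylic C4–O cleavage may stall once the phenols are free, or configuration at C3 may be lost if the acid opens a dehydration–rehydrogenation path through the isoflav-3-ene. The fallback is a radical deoxygenation and sets out from 14. NaH, CS2 and MeI (THF) would give the bis(S-methyl xanthate) F7, and Bu3SnH with AIBN (toluene, 80 °C; Barton–McCombie deoxygenation) should give the tetrabenzyl bis(isoflavan) F6. The C4 radical cannot affect C3, and the cis arrangement leaves no syn hydrogen at C3 for a Chugaev elimination. Neutral hydrogenolysis (H2, Pd/C, EtOAc/MeOH) of the benzyl ethers then comes back to the route at 15.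

**Further compounds**

F1 | step 6 | (2E,2'E)-3,3'-[oxybis(3-(benzyloxy)-2-methoxy-4,1-phenylene)]bis{1-[4-(benzyloxy)-2-(methoxymethoxy)phenyl]prop-2-en-1-one} | COc1c(/C=C/C(=O)c2ccc(OCc3ccccc3)cc2OCOC)ccc(Oc2ccc(/C=C/C(=O)c3ccc(OCc4ccccc4)cc3OCOC)c(OC)c2OCc2ccccc2)c1OCc1ccccc1
F2 | step 6 | bis(trans-epoxide) of F1 at both enone C=C bonds (racemic epoxides, diastereomer mixture) | COc1c(C2OC2C(=O)c2ccc(OCc3ccccc3)cc2OCOC)ccc(Oc2ccc(C3OC3C(=O)c3ccc(OCc4ccccc4)cc3OCOC)c(OC)c2OCc2ccccc2)c1OCc1ccccc1
F3 | step 6 | 2,2'-[oxybis(3-(benzyloxy)-2-methoxy-4,1-phenylene)]bis{3-[4-(benzyloxy)-2-(methoxymethoxy)phenyl]-3-oxopropanal} (diastereomer mixture) | COc1c(C(C=O)C(=O)c2ccc(OCc3ccccc3)cc2OCOC)ccc(Oc2ccc(C(C=O)C(=O)c3ccc(OCc4ccccc4)cc3OCOC)c(OC)c2OCc2ccccc2)c1OCc1ccccc1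
F4 | step 7 | 3,3'-[oxybis(3-(benzyloxy)-2-methoxy-4,1-phenylene)]bis[7-(benzyloxy)chroman-4-ol] (stereoisomer mixture) | COc1c(C2COc3cc(OCc4ccccc4)ccc3C2O)ccc(Oc2ccc(C3COc4cc(OCc5ccccc5)ccc4C3O)c(OC)c2OCc2ccccc2)c1OCc1ccccc1
F5 | step 7 | 3,3'-[oxybis(3-(benzyloxy)-2-methoxy-4,1-phenylene)]bis[7-(benzyloxy)-2H-chromene] | COc1c(C2=Cc3ccc(OCc4ccccc4)cc3OC2)ccc(Oc2ccc(C3=Cc4ccc(OCc5ccccc5)cc4OC3)c(OC)c2OCc2ccccc2)c1OCc1ccccc1
F6 | step 7 | (3R,3'R)-3,3'-[oxybis(3-(benzyloxy)-2-methoxy-4,1-phenylene)]bis[7-(benzyloxy)chromane] | COc1c([C@@H]2COc3cc(OCc4ccccc4)ccc3C2)ccc(Oc2ccc([C@@H]3COc4cc(OCc5ccccc5)ccc4C3)c(OC)c2OCc2ccccc2)c1OCc1ccccc1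
F7 | step 8 | bis(S-methyl xanthate) of 14 at both C4 hydroxyls, (3R,3'R,4R,4'R) | COc1c([C@@H]2COc3cc(OCc4ccccc4)ccc3[C@@H]2OC(=S)SC)ccc(Oc2ccc([C@@H]3COc4cc(OCc5ccccc5)ccc4[C@@H]3OC(=S)SC)c(OC)c2OCc2ccccc2)c1OCc1ccccc1
A1 | direct plan | 1,1'-oxybis[2-(benzyloxy)-4-chloro-3-methoxybenzene] | COc1c(Cl)ccc(Oc2ccc(Cl)c(OC)c2OCc2ccccc2)c1OCc1ccccc1
A2 | direct plan | 1,1'-oxybis{2-(benzyloxy)-3-methoxy-4-[3-(3-(triisopropylsilyloxy)phenoxy)prop-1-en-2-yl]benzene} | COc1c(C(=C)COc2cccc(O[Si](C(C)C)(C(C)C)C(C)C)c2)ccc(Oc2ccc(C(=C)COc3cccc(O[Si](C(C)C)(C(C)C)C(C)C)c3)c(OC)c2OCc2ccccc2)c1OCc1ccccc1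
A3 | direct plan | 2,2'-{oxybis[(3-(benzyloxy)-2-methoxy-4,1-phenylene)(prop-1-ene-2,3-diyl)]}bis[5-(triisopropylsilyloxy)phenol] | COc1c(C(=C)Cc2ccc(O[Si](C(C)C)(C(C)C)C(C)C)cc2O)ccc(Oc2ccc(C(=C)Cc3ccc(O[Si](C(C)C)(C(C)C)C(C)C)cc3O)c(OC)c2OCc2ccccc2)c1OCc1ccccc1
A4 | direct plan | (2R,2'R)-2,2'-[oxybis(3-(benzyloxy)-2-methoxy-4,1-phenylene)]bis{3-[2-hydroxy-4-(triisopropylsilyloxy)phenyl]propan-1-ol} | COc1c([C@@H](Cc2ccc(O[Si](C(C)C)(C(C)C)C(C)C)cc2O)CO)ccc(Oc2ccc([C@@H](Cc3ccc(O[Si](C(C)C)(C(C)C)C(C)C)cc3O)CO)c(OC)c2OCc2ccccc2)c1OCc1ccccc1
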